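**Retrosynthetic overview**
1. Target 26 ⇐ 25 ⇐ 24: fluoride desilylation, then hydrogenolysis of two aryl benzyl ethers, from the fully protected trans-lactone.
2. The γ-butyrolactone (last ring formed) ⇐ reduction/lactonisation of succinate 22. Its lactone C-3/C-4 bond ⇐ oxidative heterocoupling of the enolates of imide 13 and ester 21: one enolate is oxidised to an electrophilic α-carbonyl (enolonium-type) species, so two normally nucleophilic α-carbons are joined, and the auxiliary on 13 fixes lactone C-4.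
3. Half B (13): the dihydrobenzofuran ring is made first, by enantioselective dirhodium-carbenoid C–H insertion of aryl diazoacetate 6; then ester → CH2OTBS and a Heck reaction with an acrylimide.
4. Half A (21): erythro aryl-glycerol aryl ether by auxiliary-controlled anti-aldol of aryloxyacetyl imide 16 with O-benzylvanillin, reductive auxiliary removal, silylation.
5. Ring order: dihydrofuran ring of the benzofuran (step 4), then the butyrolactone (step 14).

Assumption: acyl oxazolidinones 11 and 15 are bought (each is otherwise one acylation of (S)-4-benzyloxazolidin-2-one), and the (R)-configured dirhodium catalyst is taken to give the (2S) ether carbon by analogy, recalled from memory, with related 2-(benzyloxy)aryl diazoacetates (the mirror-image catalyst is used if a test run shows the opposite sense).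

**Route**

Step 1
Reactants: 1 4-bromo-2-methoxyphenol
Product: 2 4-bromo-2-iodo-6-methoxyphenol
Conditions: NIS (1.05 equiv), TsOH·H2O (10 mol%), MeCN, 0 °C → rt
Reagents that add atoms: N-iodosuccinimide O=C1CCC(=O)N1I
Why: Electrophilic aromatic iodination goes ortho to the free hydroxyl because the para position carries bromine and the hydroxyl is the strongest director; no stereocentre.

Step 2
Reactants: 2 4-bromo-2-iodo-6-methoxyphenol; 3 [4-(benzyloxy)-3-methoxyphenyl]methanol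
Product: 4 2-{[4-(benzyloxy)-3-methoxyphenyl]methoxy}-5-bromo-1-iodo-3-methoxybenzene
Conditions: PPh3 (1.2 equiv), DIAD (1.2 equiv), THF, 0 °C → rt
Reagents that add atoms: none
Why: Mitsunobu etherification joins the acidic di-ortho-substituted phenol to the primary benzylic alcohol under neutral conditions that leave both aryl halides untouched.

Step 3
Reactants: 4 aryl iodide; 5 ethyl diazoacetate
Product: 6 ethyl 2-(2-{[4-(benzyloxy)-3-methoxyphenyl]methoxy}-5-bromo-3-methoxyphenyl)-2-diazoacetate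
Conditions: Pd(PPh3)4 (5 mol%), Ag2CO3 (0.5 equiv), Et3N (1.3 equiv), toluene, rt, dark
Reagents that add atoms: none
Why: Palladium-catalysed cross-coupling of an aryl iodide with the C–H bond of ethyl diazoacetate keeps the diazo group and is selective for iodide over bromide at room temperature.

Step 4
Reactants: 6 aryl diazoacetate
Product: 8 ethyl (2S,3S)-2-[4-(benzyloxy)-3-methoxyphenyl]-5-bromo-7-methoxy-2,3-dihydro-1-benzofuran-3-carboxylate, via cis-ester 7 (not isolated)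
Conditions: Rh2(R-PTTL)4 (1 mol%; PTTL = N-phthaloyl-tert-leucinate), toluene, −60 → −20 °C; then NaOEt (0.2 equiv), EtOH, 0 °C → rt
Reagents that add atoms: none
Why: Enantioselective intramolecular 1,5 C–H insertion of the dirhodium donor/acceptor carbenoid into the activated benzylic ether C–H sets C-2 as S and gives the cis ester kinetically, and ethoxide then epimerises only the ester-bearing C-3 to the more stable trans (2S,3S) isomer.

Step 5
Reactants: 8 trans ester
Product: 9 {(2S,3R)-2-[4-(benzyloxy)-3-methoxyphenyl]-5-bromo-7-methoxy-2,3-dihydro-1-benzofuran-3-yl}methanol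
Conditions: iBu2AlH (2.5 equiv), CH2Cl2, −78 → 0 °C; aq. KNaC4H4O6 work-up; recrystallise
Reagents that add atoms: none
Why: Hydride reduction of the ester gives the primary alcohol without touching the stereocentres, the aryl bromide or the benzyl ether, and recrystallisation raises 9 to enantiopurity.

Step 6
Reactants: 9 alcohol
Product: 10 (2S,3R)-2-[4-(benzyloxy)-3-methoxyphenyl]-5-bromo-3-({[tert-butyl(dimethyl)silyl]oxy}methyl)-7-methoxy-2,3-dihydro-1-benzofuran
Conditions: TBSCl (1.2 equiv), imidazole (2 equiv), DMF, rt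
Reagents that add atoms: tert-butyldimethylsilyl chloride CC(C)(C)[Si](C)(C)Cl
Why: Silylation masks the primary alcohol for the later strong-base step; stereocentres untouched.

Step 7
Reactants: 10 aryl bromide; 11 (4S)-4-benzyl-3-(prop-2-enoyl)-1,3-oxazolidin-2-one
Product: 12 (4S)-4-benzyl-3-[(2E)-3-{(2S,3R)-2-[4-(benzyloxy)-3-methoxyphenyl]-3-({[tert-butyl(dimethyl)silyl]oxy}methyl)-7-methoxy-2,3-dihydro-1-benzofuran-5-yl}prop-2-enoyl]-1,3-oxazolidin-2-one
Conditions: Pd2(dba)3 (2 mol%), [HP(tBu)3]BF4 (8 mol%), Cy2NMe (1.3 equiv), 1,4-dioxane, 70 °C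
Reagents that add atoms: none
Why: The Heck reaction of the unhindered, electron-rich aryl bromide with the acrylimide installs the three-carbon side chain and the chiral auxiliary in one operation as the E-enoyl imide.

Step 8
Reactants: 12 enoyl imide
Product: 13 (4S)-4-benzyl-3-[3-{(2S,3R)-2-[4-(benzyloxy)-3-methoxyphenyl]-3-({[tert-butyl(dimethyl)silyl]oxy}methyl)-7-methoxy-2,3-dihydro-1-benzofuran-5-yl}propanoyl]-1,3-oxazolidin-2-one (half B)
Conditions: H2 (1 atm), 10% Pd/C, Ph2S (1 mol%), EtOAc, rt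
Reagents that add atoms: none
Why: Catalytic hydrogenation over sulfide-poisoned palladium on carbon saturates the conjugated alkene while the aryl benzyl ether and the benzylic C–O bond of the dihydrobenzofuran survive.

Step 9
Reactants: 14 methyl 3-(4-hydroxy-3-methoxyphenyl)propanoate; 15 (4S)-4-benzyl-3-(chloroacetyl)-1,3-oxazolidin-2-one
Product: 16 methyl 3-[4-{2-[(4S)-4-benzyl-2-oxo-1,3-oxazolidin-3-yl]-2-oxoethoxy}-3-methoxyphenyl]propanoate
Conditions: K2CO3 (1.5 equiv), MeCN, 50 °C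
Reagents that add atoms: none
Why: Williamson ether synthesis, in which the phenoxide displaces chloride from the highly SN2-reactive α-chloro imide faster than it attacks either carbonyl.

Step 10
Reactants: 16 aryloxyacetyl imide; 17 4-(benzyloxy)-3-methoxybenzaldehyde
Product: 19 methyl 3-[4-({(2R,3R)-1-[(4S)-4-benzyl-2-oxo-1,3-oxazolidin-3-yl]-3-[4-(benzyloxy)-3-methoxyphenyl]-3-hydroxy-1-oxopropan-2-yl}oxy)-3-methoxyphenyl]propanoate, via silyl ether 18 (not isolated)
Conditions: MgCl2 (20 mol%), Et3N (2 equiv), TMSCl (1.5 equiv), EtOAc, rt; then 10% aq. citric acid, MeOH, 0 °C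
Reagents that add atoms: none
Why: Proposed new method: MgCl2 chelates both imide carbonyls so Et3N soft-enolises the acidic aryloxyacetyl group to the chelated (Z)-enolate, the aldehyde adds through a boat-like transition state on the face away from the auxiliary benzyl group to give the anti (2R,3R) aldolate, and TMSCl traps it and turns magnesium over; the closest known reaction is the magnesium-halide-catalysed direct anti-aldol of N-propionyl oxazolidinones with aromatic aldehydes.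

Step 11
Reactants: 19 anti-aldol imide
Product: 20 methyl 3-[4-({(1R,2S)-1-[4-(benzyloxy)-3-methoxyphenyl]-1,3-dihydroxypropan-2-yl}oxy)-3-methoxyphenyl]propanoate (erythro)
Conditions: NaBH4 (4 equiv), THF/H2O (4:1), 0 °C → rt
Reagents that add atoms: none
Why: Reductive cleavage of the activated N-acyl oxazolidinone by borohydride gives the primary alcohol and releases the auxiliary while the plain methyl ester is reduced far more slowly; both stereocentres are unchanged (the C-2 descriptor changes only by priority).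

Step 12
Reactants: 20 diol
Product: 21 methyl 3-[4-({(1R,2S)-1-[4-(benzyloxy)-3-methoxyphenyl]-1,3-bis{[tert-butyl(dimethyl)silyl]oxy}propan-2-yl}oxy)-3-methoxyphenyl]propanoate (half A)
Conditions: TBSOTf (2.5 equiv), 2,6-lutidine (3.5 equiv), CH2Cl2, −78 → 0 °C
Reagents that add atoms: tert-butyldimethylsilyl trifluoromethanesulfonate CC(C)(C)[Si](C)(C)OS(=O)(=O)C(F)(F)F
Why: Silylation with the silyl triflate covers the primary and the hindered benzylic hydroxyl so that no acidic O–H remains for the enolate step.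

Step 13
Reactants: 13 imide (half B); 21 ester (half A)
Product: 22 methyl (3R)-4-[(4S)-4-benzyl-2-oxo-1,3-oxazolidin-3-yl]-2-(half A arylmethyl)-3-(half B arylmethyl)-4-oxobutanoate (both C-2 epimers)
Conditions: 13 (1.0 equiv) + 21 (1.5 equiv), LiN(iPr)2 (2.6 equiv), THF, −78 °C, 30 min; then Fe(acac)3 (2.6 equiv), THF, −78 °C → rt
Reagents that add atoms: none
Why: In this oxidative enolate heterocoupling both partners are lithium enolates and one-electron oxidation by Fe(acac)3 turns one of them into an electrophilic α-carbonyl radical (enolonium equivalent) that the other captures; the chelated (Z)-imide enolate reacts on the face away from the auxiliary benzyl group, as in its alkylations, which fixes C-3 as R, while the epimerisable C-2 forms as a mixture that step 14 corrects.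

Step 14
Reactants: 22 coupled succinate
Product: 24 fully protected (3R,4R)-lactone (tris-TBS ether and bis-benzyl ether of the target), via hydroxy ester 23 (not isolated)
Conditions: NaBH4 (5 equiv), THF/H2O (4:1), 0 °C → rt; extractive work-up; then DBU (1 equiv), toluene, 60 °C
Reagents that add atoms: none
Why: Chemoselective borohydride reduction of the imide frees the primary alcohol, which lactonises onto the neighbouring methyl ester, and DBU equilibrates the α-carbon to the thermodynamically preferred trans-3,4-dibenzyl lactone, giving (3R,4R).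

Step 15
Reactants: 24 protected lactone
Product: 25 target bis(benzyl ether) (triol)
Conditions: Bu4NF (4.5 equiv), AcOH (4.5 equiv), THF, 0 °C → rt
Reagents that add atoms: none
Why: Acetic-acid-buffered fluoride desilylation removes the three silyl ethers without opening the lactone or ionising the benzylic positions.

Step 16
Reactants: 25 bis(benzyl ether)
Product: 26 target
Conditions: H2 (1 atm), 10% Pd/C, EtOAc/EtOH (1:1), rt, stopped at full conversion (about 1–2 h)
Reagents that add atoms: none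
Why: Hydrogenolysis cleaves the two aryl benzyl ethers quickly under neutral conditions, whereas the benzylic alcohol and the benzylic ether bond of the dihydrobenzofuran react much more slowly.

**Compound list**

1 | 4-bromo-2-methoxyphenol | COc1cc(Br)ccc1O | starting material
2 | 4-bromo-2-iodo-6-methoxyphenol | COc1cc(Br)cc(I)c1O | intermediate
3 | [4-(benzyloxy)-3-methoxyphenyl]methanol | COc1cc(CO)ccc1OCc1ccccc1 | starting material
4 | 2-{[4-(benzyloxy)-3-methoxyphenyl]methoxy}-5-bromo-1-iodo-3-methoxybenzene | COc1cc(Br)cc(I)c1OCc1ccc(OCc2ccccc2)c(OC)c1 | intermediate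
5 | ethyl diazoacetate | CCOC(=O)C=[N+]=[N-] | starting material
6 | ethyl 2-(2-{[4-(benzyloxy)-3-methoxyphenyl]methoxy}-5-bromo-3-methoxyphenyl)-2-diazoacetate | CCOC(=O)C(=[N+]=[N-])c1cc(Br)cc(OC)c1OCc1ccc(OCc2ccccc2)c(OC)c1 | intermediate
7 | ethyl (2S,3R)-2-[4-(benzyloxy)-3-methoxyphenyl]-5-bromo-7-methoxy-2,3-dihydro-1-benzofuran-3-carboxylate (cis, not isolated) | Brc1cc(OC)c2c(c1)[C@@H](C(=O)OCC)[C@@H](c1ccc(OCc3ccccc3)c(OC)c1)O2 | intermediate
8 | ethyl (2S,3S)-2-[4-(benzyloxy)-3-methoxyphenyl]-5-bromo-7-methoxy-2,3-dihydro-1-benzofuran-3-carboxylate (trans) | Brc1cc(OC)c2c(c1)[C@H](C(=O)OCC)[C@@H](c1ccc(OCc3ccccc3)c(OC)c1)O2 | intermediate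
9 | {(2S,3R)-2-[4-(benzyloxy)-3-methoxyphenyl]-5-bromo-7-methoxy-2,3-dihydro-1-benzofuran-3-yl}methanol | Brc1cc(OC)c2c(c1)[C@H](CO)[C@@H](c1ccc(OCc3ccccc3)c(OC)c1)O2 | intermediate
10 | (2S,3R)-2-[4-(benzyloxy)-3-methoxyphenyl]-5-bromo-3-({[tert-butyl(dimethyl)silyl]oxy}methyl)-7-methoxy-2,3-dihydro-1-benzofuran | Brc1cc(OC)c2c(c1)[C@H](CO[Si](C)(C)C(C)(C)C)[C@@H](c1ccc(OCc3ccccc3)c(OC)c1)O2 | intermediate
11 | (4S)-4-benzyl-3-(prop-2-enoyl)-1,3-oxazolidin-2-one | C=CC(=O)N1[C@@H](Cc2ccccc2)COC1=O | starting material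
12 | (4S)-4-benzyl-3-[(2E)-3-{(2S,3R)-2-[4-(benzyloxy)-3-methoxyphenyl]-3-({[tert-butyl(dimethyl)silyl]oxy}methyl)-7-methoxy-2,3-dihydro-1-benzofuran-5-yl}prop-2-enoyl]-1,3-oxazolidin-2-one | O=C(/C=C/c1cc(OC)c2c(c1)[C@H](CO[Si](C)(C)C(C)(C)C)[C@@H](c1ccc(OCc3ccccc3)c(OC)c1)O2)N1[C@@H](Cc2ccccc2)COC1=O | intermediate
13 | (4S)-4-benzyl-3-[3-{(2S,3R)-2-[4-(benzyloxy)-3-methoxyphenyl]-3-({[tert-butyl(dimethyl)silyl]oxy}methyl)-7-methoxy-2,3-dihydro-1-benzofuran-5-yl}propanoyl]-1,3-oxazolidin-2-one (half B) | O=C(CCc1cc(OC)c2c(c1)[C@H](CO[Si](C)(C)C(C)(C)C)[C@@H](c1ccc(OCc3ccccc3)c(OC)c1)O2)N1[C@@H](Cc2ccccc2)COC1=O | intermediate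
14 | methyl 3-(4-hydroxy-3-methoxyphenyl)propanoate | COC(=O)CCc1ccc(O)c(OC)c1 | starting material
15 | (4S)-4-benzyl-3-(chloroacetyl)-1,3-oxazolidin-2-one | O=C(CCl)N1[C@@H](Cc2ccccc2)COC1=O | starting material
16 | methyl 3-[4-{2-[(4S)-4-benzyl-2-oxo-1,3-oxazolidin-3-yl]-2-oxoethoxy}-3-methoxyphenyl]propanoate | COC(=O)CCc1ccc(OCC(=O)N2[C@@H](Cc3ccccc3)COC2=O)c(OC)c1 | intermediate
17 | 4-(benzyloxy)-3-methoxybenzaldehyde | O=Cc1ccc(OCc2ccccc2)c(OC)c1 | starting material
18 | O-trimethylsilyl ether of 19, (2R,3R) (not isolated) | COC(=O)CCc1ccc(O[C@@H](C(=O)N2[C@@H](Cc3ccccc3)COC2=O)[C@H](O[Si](C)(C)C)c2ccc(OCc3ccccc3)c(OC)c2)c(OC)c1 | intermediate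
19 | methyl 3-[4-({(2R,3R)-1-[(4S)-4-benzyl-2-oxo-1,3-oxazolidin-3-yl]-3-[4-(benzyloxy)-3-methoxyphenyl]-3-hydroxy-1-oxopropan-2-yl}oxy)-3-methoxyphenyl]propanoate | COC(=O)CCc1ccc(O[C@@H](C(=O)N2[C@@H](Cc3ccccc3)COC2=O)[C@H](O)c2ccc(OCc3ccccc3)c(OC)c2)c(OC)c1 | intermediate
20 | methyl 3-[4-({(1R,2S)-1-[4-(benzyloxy)-3-methoxyphenyl]-1,3-dihydroxypropan-2-yl}oxy)-3-methoxyphenyl]propanoate | COC(=O)CCc1ccc(O[C@@H](CO)[C@H](O)c2ccc(OCc3ccccc3)c(OC)c2)c(OC)c1 | intermediate
21 | methyl 3-[4-({(1R,2S)-1-[4-(benzyloxy)-3-methoxyphenyl]-1,3-bis{[tert-butyl(dimethyl)silyl]oxy}propan-2-yl}oxy)-3-methoxyphenyl]propanoate (half A) | COC(=O)CCc1ccc(O[C@@H](CO[Si](C)(C)C(C)(C)C)[C@H](O[Si](C)(C)C(C)(C)C)c2ccc(OCc3ccccc3)c(OC)c2)c(OC)c1 | intermediate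
22 | methyl (3R)-4-[(4S)-4-benzyl-2-oxo-1,3-oxazolidin-3-yl]-2-{[aryl of 21]methyl}-3-{[benzofuranyl of 13]methyl}-4-oxobutanoate (C-2 left unspecified: both epimers) | O=C([C@H](Cc1cc(OC)c2c(c1)[C@H](CO[Si](C)(C)C(C)(C)C)[C@@H](c1ccc(OCc3ccccc3)c(OC)c1)O2)C(Cc1ccc(O[C@@H](CO[Si](C)(C)C(C)(C)C)[C@H](O[Si](C)(C)C(C)(C)C)c2ccc(OCc3ccccc3)c(OC)c2)c(OC)c1)C(=O)OC)N1[C@@H](Cc2ccccc2)COC1=O | intermediate
23 | methyl (3R)-4-hydroxy-2-{[aryl of 21]methyl}-3-{[benzofuranyl of 13]methyl}butanoate (C-2 epimers, not isolated) | OC[C@H](Cc1cc(OC)c2c(c1)[C@H](CO[Si](C)(C)C(C)(C)C)[C@@H](c1ccc(OCc3ccccc3)c(OC)c1)O2)C(Cc1ccc(O[C@@H](CO[Si](C)(C)C(C)(C)C)[C@H](O[Si](C)(C)C(C)(C)C)c2ccc(OCc3ccccc3)c(OC)c2)c(OC)c1)C(=O)OC | intermediate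
24 | (3R,4R)-3-{[4-({(1R,2S)-1-[4-(benzyloxy)-3-methoxyphenyl]-1,3-bis{[tert-butyl(dimethyl)silyl]oxy}propan-2-yl}oxy)-3-methoxyphenyl]methyl}-4-{[(2S,3R)-2-[4-(benzyloxy)-3-methoxyphenyl]-3-({[tert-butyl(dimethyl)silyl]oxy}methyl)-7-methoxy-2,3-dihydro-1-benzofuran-5-yl]methyl}oxolan-2-one | COc1cc([C@@H](O[Si](C)(C)C(C)(C)C)[C@H](CO[Si](C)(C)C(C)(C)C)Oc2ccc(C[C@H]3C(=O)OC[C@@H]3Cc3cc(OC)c4c(c3)[C@H](CO[Si](C)(C)C(C)(C)C)[C@@H](c3ccc(OCc5ccccc5)c(OC)c3)O4)cc2OC)ccc1OCc1ccccc1 | intermediate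
25 | (3R,4R)-3-{[4-({(1R,2S)-1-[4-(benzyloxy)-3-methoxyphenyl]-1,3-dihydroxypropan-2-yl}oxy)-3-methoxyphenyl]methyl}-4-{[(2S,3R)-2-[4-(benzyloxy)-3-methoxyphenyl]-3-(hydroxymethyl)-7-methoxy-2,3-dihydro-1-benzofuran-5-yl]methyl}oxolan-2-one | COc1cc([C@@H](O)[C@H](CO)Oc2ccc(C[C@H]3C(=O)OC[C@@H]3Cc3cc(OC)c4c(c3)[C@H](CO)[C@@H](c3ccc(OCc5ccccc5)c(OC)c3)O4)cc2OC)ccc1OCc1ccccc1 | intermediate
26 | (3R,4R)-3-{[4-({(1R,2S)-1,3-dihydroxy-1-(4-hydroxy-3-methoxyphenyl)propan-2-yl}oxy)-3-methoxyphenyl]methyl}-4-{[(2S,3R)-2-(4-hydroxy-3-methoxyphenyl)-3-(hydroxymethyl)-7-methoxy-2,3-dihydro-1-benzofuran-5-yl]methyl}oxolan-2-one (CNP0298853.1) | COc1cc([C@@H](O)[C@H](CO)Oc2ccc(C[C@H]3C(=O)OC[C@@H]3Cc3cc(OC)c4c(c3)[C@H](CO)[C@@H](c3ccc(O)c(OC)c3)O4)cc2OC)ccc1O | target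

**Step count:** 16 steps in total. Longest linear sequence: 12 steps (steps 1–8, then 13–16); half A (steps 9–12) is made in parallel.

**Three steps most likely to fail, with fallbacks**

Step 13 (oxidative heterocoupling of two large, fully elaborated enolates) is the main risk: homodimers and low conversion are possible, and the facial control by the auxiliary is inferred from alkylation behaviour. The fallback sets out from 21 (with 13) and comes back at 22. Ester 21 is hydroxylated at the α-carbon (KN(SiMe3)2, then 2-(phenylsulfonyl)-3-phenyloxaziridine, THF, −78 °C) to the α-hydroxy ester F1, either epimer being usable. F1 is converted with Tf2O and 2,6-lutidine (CH2Cl2, −78 °C) into the α-triflyloxy ester F2, a two-electron enolonium equivalent. The sodium enolate of 13 (NaN(SiMe3)2, THF, −78 → −30 °C) displaces the triflate in an SN2 reaction on the same auxiliary-controlled face and gives 22, whose C-2 epimers again converge in step 14.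

Step 10 (magnesium-catalysed anti-aldol on an α-aryloxy imide) is an untested substrate class; wrong diastereoselectivity or retro-aldol would give threo material. The fallback sets out from 14 and comes back at 21. Phenol 14 is alkylated (K2CO3, MeCN) with the enantiomeric (4R)-4-benzyl-3-(chloroacetyl)oxazolidin-2-one to the (R)-imide F3. A dibutylboron-triflate syn-aldol (Bu2BOTf, iPr2NEt, CH2Cl2, −78 → 0 °C) with 17 gives the (2R,3S) syn adduct F4. NaBH4 in THF/H2O gives the threo (1S,2S)-diol F5, and TBSCl/imidazole protects only the primary hydroxyl to give the mono-silyl ether F6. Mitsunobu inversion at the benzylic carbon (4-nitrobenzoic acid, PPh3, DIAD) gives the (1R,2S) 4-nitrobenzoate F7. K2CO3 in MeOH frees the erythro alcohol F8, and TBSOTf/2,6-lutidine gives 21.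

Step 4 (enantioselective C–H insertion) may give lower enantiomeric excess, or the opposite sense, on this tri-oxygenated substrate. The fallback sets out from 6 and comes back at 9, replacing catalyst control by a resolution through diastereomers. Rh2(OAc)4 in CH2Cl2 gives the racemic cis ester, that is 7 together with its mirror image, the ent-cis ester F9 (not isolated). NaOEt/EtOH gives 8 together with its enantiomer, the (2R,3R) trans ester F10, and iBu2AlH gives 9 together with the (2R,3S) alcohol F11. Esterification with (S)-2-methoxy-2-phenylacetic acid (DCC, DMAP, CH2Cl2) gives two diastereomeric esters, the (2S,3R) mandelate F12 and the (2R,3S) mandelate F13, which are separated by chromatography and crystallisation. K2CO3 in MeOH on F12 returns enantiopure 9.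

**Further compounds**

F1 | step 13 | methyl 2-hydroxy-3-[4-({(1R,2S)-1-[4-(benzyloxy)-3-methoxyphenyl]-1,3-bis{[tert-butyl(dimethyl)silyl]oxy}propan-2-yl}oxy)-3-methoxyphenyl]propanoate (C-2 epimers) | COC(=O)C(O)Cc1ccc(O[C@@H](CO[Si](C)(C)C(C)(C)C)[C@H](O[Si](C)(C)C(C)(C)C)c2ccc(OCc3ccccc3)c(OC)c2)c(OC)c1
F2 | step 13 | methyl 2-{[(trifluoromethyl)sulfonyl]oxy}-3-[4-({(1R,2S)-1-[4-(benzyloxy)-3-methoxyphenyl]-1,3-bis{[tert-butyl(dimethyl)silyl]oxy}propan-2-yl}oxy)-3-methoxyphenyl]propanoate (C-2 epimers) | COC(=O)C(OS(=O)(=O)C(F)(F)F)Cc1ccc(O[C@@H](CO[Si](C)(C)C(C)(C)C)[C@H](O[Si](C)(C)C(C)(C)C)c2ccc(OCc3ccccc3)c(OC)c2)c(OC)c1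
F3 | step 10 | methyl 3-[4-{2-[(4R)-4-benzyl-2-oxo-1,3-oxazolidin-3-yl]-2-oxoethoxy}-3-methoxyphenyl]propanoate | COC(=O)CCc1ccc(OCC(=O)N2[C@H](Cc3ccccc3)COC2=O)c(OC)c1
F4 | step 10 | methyl 3-[4-({(2R,3S)-1-[(4R)-4-benzyl-2-oxo-1,3-oxazolidin-3-yl]-3-[4-(benzyloxy)-3-methoxyphenyl]-3-hydroxy-1-oxopropan-2-yl}oxy)-3-methoxyphenyl]propanoate | COC(=O)CCc1ccc(O[C@@H](C(=O)N2[C@H](Cc3ccccc3)COC2=O)[C@@H](O)c2ccc(OCc3ccccc3)c(OC)c2)c(OC)c1
F5 | step 10 | methyl 3-[4-({(1S,2S)-1-[4-(benzyloxy)-3-methoxyphenyl]-1,3-dihydroxypropan-2-yl}oxy)-3-methoxyphenyl]propanoate | COC(=O)CCc1ccc(O[C@@H](CO)[C@@H](O)c2ccc(OCc3ccccc3)c(OC)c2)c(OC)c1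
F6 | step 10 | methyl 3-[4-({(1S,2S)-1-[4-(benzyloxy)-3-methoxyphenyl]-3-{[tert-butyl(dimethyl)silyl]oxy}-1-hydroxypropan-2-yl}oxy)-3-methoxyphenyl]propanoate | COC(=O)CCc1ccc(O[C@@H](CO[Si](C)(C)C(C)(C)C)[C@@H](O)c2ccc(OCc3ccccc3)c(OC)c2)c(OC)c1
F7 | step 10 | (1R,2S)-1-[4-(benzyloxy)-3-methoxyphenyl]-3-{[tert-butyl(dimethyl)silyl]oxy}-2-[2-methoxy-4-(3-methoxy-3-oxopropyl)phenoxy]propyl 4-nitrobenzoate | COC(=O)CCc1ccc(O[C@@H](CO[Si](C)(C)C(C)(C)C)[C@H](OC(=O)c2ccc(cc2)[N+](=O)[O-])c2ccc(OCc3ccccc3)c(OC)c2)c(OC)c1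
F8 | step 10 | methyl 3-[4-({(1R,2S)-1-[4-(benzyloxy)-3-methoxyphenyl]-3-{[tert-butyl(dimethyl)silyl]oxy}-1-hydroxypropan-2-yl}oxy)-3-methoxyphenyl]propanoate | COC(=O)CCc1ccc(O[C@@H](CO[Si](C)(C)C(C)(C)C)[C@H](O)c2ccc(OCc3ccccc3)c(OC)c2)c(OC)c1
F9 | step 4 | ethyl (2R,3S)-2-[4-(benzyloxy)-3-methoxyphenyl]-5-bromo-7-methoxy-2,3-dihydro-1-benzofuran-3-carboxylate (cis, enantiomer of 7) | Brc1cc(OC)c2c(c1)[C@H](C(=O)OCC)[C@H](c1ccc(OCc3ccccc3)c(OC)c1)O2
F10 | step 4 | ethyl (2R,3R)-2-[4-(benzyloxy)-3-methoxyphenyl]-5-bromo-7-methoxy-2,3-dihydro-1-benzofuran-3-carboxylate (trans, enantiomer of 8) | Brc1cc(OC)c2c(c1)[C@@H](C(=O)OCC)[C@H](c1ccc(OCc3ccccc3)c(OC)c1)O2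
F11 | step 4 | {(2R,3S)-2-[4-(benzyloxy)-3-methoxyphenyl]-5-bromo-7-methoxy-2,3-dihydro-1-benzofuran-3-yl}methanol (enantiomer of 9) | Brc1cc(OC)c2c(c1)[C@@H](CO)[C@H](c1ccc(OCc3ccccc3)c(OC)c1)O2
F12 | step 4 | {(2S,3R)-2-[4-(benzyloxy)-3-methoxyphenyl]-5-bromo-7-methoxy-2,3-dihydro-1-benzofuran-3-yl}methyl (2S)-2-methoxy-2-phenylacetate | Brc1cc(OC)c2c(c1)[C@H](COC(=O)[C@@H](OC)c1ccccc1)[C@@H](c1ccc(OCc3ccccc3)c(OC)c1)O2
F13 | step 4 | {(2R,3S)-2-[4-(benzyloxy)-3-methoxyphenyl]-5-bromo-7-methoxy-2,3-dihydro-1-benzofuran-3-yl}methyl (2S)-2-methoxy-2-phenylacetate | Brc1cc(OC)c2c(c1)[C@@H](COC(=O)[C@@H](OC)c1ccccc1)[C@H](c1ccc(OCc3ccccc3)c(OC)c1)O2
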